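The earlier runs and the new flask come from a simulation for substances that don't exist, and the scatter is random.

Slowness was my first question, and the earlier runs answered it. The product in alder read 90.3% at 1.67 d and 90.1% at 3.00 d, so that flask had stopped rising, and the time asked for the new flasks lay beyond both readings.

| flask | electrophile | nucleophile | free base | scavenger | remark | time |
|---|---|---|---|---|---|---|
| alder | 0.28 M | 0.252 M | 0.308 M | 0.63 M | run made earlier |  |
| elm | 0.28 M | 0.252 M | 0.308 M | 0.21 M | run made earlier |  |
| south | 0.28 M | 0.252 M | 0.310 M | 0.420 M |  | 8.0 d |
| south-west | 0.28 M | 0.252 M | 0.400 M | 0.420 M |  | 8.0 d |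

| run | time / d | electrophile / % | product / % |
|---|---|---|---|
| alder | 0.208 | 16.6 | 83.7 |
| alder | 0.333 | 13.5 | 86.6 |
| alder | 0.625 | 10.7 | 89.4 |
| alder | 1.04 | 9.8 | 89.7 |
| alder | 1.67 | 9.7 | 90.3 |
| alder | 3.00 | 10.5 | 90.1 |
| elm | 0.208 | 15.9 | 83.1 |
| elm | 0.500 | 11.3 | 88.9 |
| elm | 1.04 | 9.8 | 89.9 |
| elm | 1.67 | 10.1 | 90.0 |
| elm | 2.00 | 10.3 | 90.4 |
| elm | 3.00 | 9.8 | 89.1 |

(standard deviation of a reading: 0.3 percentage points)

- acid set free is meant together with its idle adduct
- the earlier runs were read with a standard deviation of 0.3 percentage points
- steps that have been proposed: acid set free + scavenger -> scavenged by-product; acid set free + free base <-> salt of the base; nucleophile + acid set free <-> protonated nucleophile; electrophile + acid set free <-> idle adduct; electrophile + nucleophile -> acid set free + product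

* part of the electrophile that has reacted at the end, south
* part of the electrophile that has reacted at the end, south-west
* what raising the concentration of free base from its lowest to its highest value here does to the part of the electrophile that has reacted (changes below 5 percentage points count as none) (it rises / it falls / no change)

I therefore kept a ledger of the nucleophile, the limiting reagent, charged at 0.252 M against 0.28 M of electrophile. Each mole of it can stand as nucleophile, as protonated nucleophile or as product, and each mole of product takes one mole of electrophile. Dividing the two charges gave 90.0%. This is the ceiling C, the part of the electrophile that the nucleophile charged can turn into product.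

I expected the protonated entry to be empty at the end, since the free base charged in south, 0.310 M, exceeds the nucleophile charged and can take up the acid set free. The electrophile's side closed in alder: at 1.67 d, electrophile and product together read 100%, which showed no entry for the idle adduct within the scatter. Elm, with a third of alder's scavenger, read 90.0% of product at 1.67 d, so the plateau showed no mark of the scavenger. South and south-west carry the same two charges, so I reckoned the same C for both.

The forecast gave 90% for south, 90% for south-west and no change, saying of the plateau: “That is simply the charge ratio”.

The flasks gave 90.0% in south and 90.0% in south-west, hence no change, and both stood at the ceiling of 90.0%.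

    acid set free + scavenger → scavenged by-product (k = 6.60 M⁻¹ min⁻¹)
    acid set free + free base ⇌ salt of the base, settled at all times (K = 29000 M⁻¹)
    nucleophile + acid set free ⇌ protonated nucleophile, settled at all times (K = 150 M⁻¹)
    electrophile + acid set free ⇌ idle adduct, settled at all times (K = 36.0 M⁻¹)
    electrophile + nucleophile → acid set free + product (k = 0.100 M⁻¹ min⁻¹)

In south, the half-life of the nucleophile by the step to product was 0.75 h at 0.0238 d, far shorter than the 8.0 d of the run. At 8.00 d the ledger of south read product 90.0% of the electrophile charged, nucleophile 0% of its own charge and protonated nucleophile 0 M.

A neighbouring flask is south with 0.15 M of nucleophile in place of its charge, and its ceiling is 53.6%. Computed, that neighbour gave 53.6%, with 0% of its nucleophile left.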